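## Structural features

The target is a 1,7,8,8a-tetrahydro-6H-isochromen-6-one (locants O2, C1H2, C3, C4, C4a, C5, C6, C7, C8, C8a): carbocyclic ring A (C4a–C5–C6–C7–C8–C8a) is fused along C4a–C8a to dihydropyran ring B (O2–C1–C8a–C4a–C4–C3). A push–pull system runs through both rings, O2–C3=C4–C4a=C5–C6=O, a doubly vinylogous ester extended by the (E)-propenyl group on C3; its enol ether end is acid-labile. Ring A carries three contiguous stereocentres: C7 (R; tertiary alcohol with a methyl group next to the C6 ketone, an alpha-ketol), C8 (S; secondary alcohol esterified by orsellinic acid) and C8a (S; the methine that bears C1). Their arrangement is all-trans: 7-OH and the C1 branch lie on one face, the ester oxygen and the 7-methyl group on the other, so H8 and H8a are trans. Fragile points are C8a–H (gamma to the dienone and beta to the acyloxy group, hence prone to base-induced elimination), the tertiary ketol, the two free phenols and the di-ortho-substituted aroyl group, which is slow to put on a hindered alcohol. The real difficulty is the triad C7/C8/C8a: it ends at the trigonal carbon C4a, so the target offers no fourth stereocentre from which to relay it, and ring B is too labile to be made early. The key step exploits the fact that C4a carries a carbon branch (C4), lies para to the methyl-bearing C7 and next to C8a, while C8 is oxygenated: this is the substitution pattern of carvone (C1 = C8, C2 = C7, C5 = C4a, C6 = C8a), so C4a can hold a temporary stereocentre whose isopropenyl group is cut off at the ring–side-chain bond and replaced by the two carbons C4 and C3.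

## Logic of the disconnections

19 to 18: the O2–C3 bond is cut. The acid- and base-sensitive dienol ether is then formed last, by an isomerisation that adds no atoms. The bicycle becomes a monocycle with a primary alcohol and an alkyne. The forward step must close 6-endo at C3 and not 5-exo at C4.

18 to 17: three O–Si bonds are cut. One fluoride operation must free both phenols and the C1 alcohol without base strong enough to remove H8a.

17 to 15 (through 16): the C4a=C5 double bond and the C6 carbonyl are traced back to C4a–H/C5–H2 and a C6 carbinol. This removes the base-sensitive vinylogous system from all earlier intermediates and turns C4a back into an sp3 centre. The forward oxidation must stop at the enone; the quaternary C7 ensures that enolisation can only go towards C5.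

15 to 13 + 14: the C3–C(propenyl) bond is cut (sp–sp2 coupling). The propenyl alkene is thereby kept out of the osmylation step. The coupling must retain the E geometry.

13 to 12: the C6–O and C7–O bonds are cut, back to a C6=C7 alkene. Both oxygens and the C7 stereocentre come from one suprafacial addition. The forward step must add on the face opposite to the C8 aroyloxy group.

12 to 11 + 3: the ester C–O8 bond is cut at the stage of a robust allylic alcohol, not at the end on the dienone. This removes the late hindered acylation and gives the next step a bulky directing group. The forward step must acylate a hindered secondary alkoxide with a di-ortho-substituted aroyl chloride.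

11 to 9 (through 10): the C8–H bond (back to the C8 ketone) and the C(sp)–H bond (back to the silyl alkyne) are cut. Hydride must add 1,2 and axially so that O8 ends trans to the C8a branch.

9 to 6 + 7 (key disconnection): the C4a–C4 bond is cut. In the forward direction the ring–isopropenyl C–C bond of 6 is cleaved and the C4a radical is alkynylated by 7. This maps ring A with its C7 methyl group, the C8 oxygen and a controlling stereocentre at C4a onto 4, and delivers C4 and C3 in one operation. The demand is chemoselective ozonolysis beside an enone and efficient radical capture. In one sentence, the route is the iron-mediated ozonolytic cleavage of the ring–isopropenyl bond of 6 with alkynylation of the C4a radical by 7; this sentence does not fit a dearomatisation route.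

6 to 5 to 4: the O–Si bond and then the C8a–C1 bond are cut (aldol with a one-carbon aldehyde). The electrophile must enter trans to the isopropenyl group of 4.

3 to 2 to 1: the C–Cl bond and three O–Si bonds are cut. The acid chloride must be formed without free acid, which would strip the aryl silyl ethers.

## Other disconnections considered

Alternative 1: (the first that comes to mind) cut O2–C3 and the C7–OH bond as in azaphilone chemistry. Cycloisomerisation of alkynyl benzaldehyde A1 and hydroxylative dearomatisation at C7 would give the fully unsaturated dione A2; the target would follow by reduction at C1/C8a and at C8 and acylation of O8. Ground for preferring the chosen plan: A2 holds C1 and C8 one oxidation level too high. The two stereocentres that distinguish this target from ordinary azaphilones (C8, C8a) would therefore have to be set by a conjugate reduction of the vinylogous ester O2–C1=C8a–C8=O and a ketone reduction on a polyenone that offers C6, C3 and the propenyl group as competing sites. The dearomatisation needs a chiral oxidant or an enzyme for the one stereocentre it creates. The hindered acylation of O8 with 3 would come last, on the most fragile intermediate.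

Alternative 2: cut C6–C7, a union of two carbonyl carbons by polarity reversal. An intramolecular crossed benzoin reaction under N-heterocyclic carbene catalysis would take keto aldehyde A3 to ketol A4. Ground: A3 still needs C8 and C8a (and a centre at C4a) set in an open chain, so the cut removes only one of the three stereocentres. The facial selectivity at C7 would depend on a transition state in which the C8 silyloxy group and the C8a branch compete. An enal version is excluded by homoenolate pathways, so the C4a=C5 bond has to be introduced afterwards as in the chosen plan, at the cost of more steps.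

Alternative 3: cut C5–C4a and C8–C8a. A Diels–Alder reaction of silyloxy diene A5 with dienoate A6 would give cyclohexene silyl enol ether A7, followed by Rubottom oxidation at C7. Ground: the endo transition state places the C8 methoxy group and the C8a ester cis, whereas the target needs them trans, and correcting C8a means enolising an ester that carries a beta leaving group. The methoxy group would later have to be exchanged for the aroyl group. The absolute configuration would rest on a chiral Lewis acid acting on an acid-sensitive diene. The chosen plan obtains the same ring with absolute and relative control from 4.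

Key step: step 5

Remark: TBS = tert-butyldimethylsilyl; 1, 4, 7 and 14 are taken as purchased; the minor C4a epimer that step 5 may give is carried along, because C4a becomes trigonal in step 10.

## Steps

Step 1
Reactants: 1 orsellinic acid (2,4-dihydroxy-6-methylbenzoic acid)
Product: 2 TBS 2,4-bis(TBS-oxy)-6-methylbenzoate
Conditions: TBSCl (3.5 equiv), imidazole, DMF, 0 to 25 °C
Reagents that add atoms: tert-butyldimethylsilyl chloride, CC(C)(C)[Si](C)(C)Cl
Why: Exhaustive silylation of a hydroxy acid; the aryl silyl ethers should survive alkoxide acylation, osmylation and hypervalent iodine and fall off with fluoride, and the silyl ester is the direct precursor of the acid chloride.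

Step 2
Reactants: 2 TBS 2,4-bis(TBS-oxy)-6-methylbenzoate
Product: 3 2,4-bis(TBS-oxy)-6-methylbenzoyl chloride
Conditions: (COCl)2, DMF (cat.), CH2Cl2, 0 to 25 °C
Reagents that add atoms: oxalyl chloride, O=C(Cl)C(Cl)=O
Why: Vilsmeier-type conversion of a silyl ester into the acid chloride under neutral conditions; no free HCl is formed, so the aryl silyl ethers and the electron-rich ring should be left intact.

Step 3
Reactants: 4 (S)-(+)-carvone
Product: 5 (5S,6S)-6-(hydroxymethyl)-2-methyl-5-(prop-1-en-2-yl)cyclohex-2-en-1-one
Conditions: LiN(iPr)2, THF, −78 °C; CH2O (gas from cracked paraformaldehyde), −78 °C; aq. NH4Cl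
Reagents that add atoms: formaldehyde, C=O
Why: Kinetic deprotonation at the saturated alpha carbon (the future C8a) and aldol addition to formaldehyde; the electrophile should enter trans to the neighbouring isopropenyl group, so C8a is set from the carvone stereocentre (the trans isomer is also the more stable one).

Step 4
Reactants: 5 (5S,6S)-6-(hydroxymethyl)-2-methyl-5-(prop-1-en-2-yl)cyclohex-2-en-1-one
Product: 6 (5S,6S)-6-[(TBS-oxy)methyl]-2-methyl-5-(prop-1-en-2-yl)cyclohex-2-en-1-one
Conditions: TBSCl, imidazole, CH2Cl2, 0 °C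
Reagents that add atoms: tert-butyldimethylsilyl chloride, CC(C)(C)[Si](C)(C)Cl
Why: Silylation of the primary alcohol blocks retro-aldol cleavage and dehydration of the beta-hydroxy ketone and masks the future O2 until the last step.

Step 5
Reactants: 6 (5S,6S)-6-[(TBS-oxy)methyl]-2-methyl-5-(prop-1-en-2-yl)cyclohex-2-en-1-one; 7 1-methyl-4-{[(trimethylsilyl)ethynyl]sulfonyl}benzene
Product: 9 (5S,6S)-6-[(TBS-oxy)methyl]-2-methyl-5-[(trimethylsilyl)ethynyl]cyclohex-2-en-1-one, via methoxy hydroperoxide 8 (not isolated)
Conditions: O3, MeOH, −78 °C; then 7, FeSO4·7H2O (cat.), L-ascorbic acid, MeOH, 0 to 25 °C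
Reagents that add atoms: ozone, [O-][O+]=O; methanol, CO (their atoms reach intermediate 8 and the by-products, not 9)
Why: Ozone should add only to the isolated 1,1-disubstituted alkene (the ring alkene is deactivated by the conjugated carbonyl); the primary ozonide collapses to formaldehyde and a carbonyl oxide that methanol traps as methoxy hydroperoxide 8. Divalent iron cleaves the O–O bond by single-electron transfer, and the alkoxyl radical undergoes beta-scission of the ring–side-chain C–C bond, releasing methyl acetate and the secondary C4a radical (scission towards a methyl radical is much slower). This nucleophilic radical adds to the sulfonyl-bearing carbon of 7 and the vinyl radical expels the sulfonyl radical, which forms the C4a–C4 bond as a C(sp3)–C(sp) bond; ascorbic acid returns trivalent iron to divalent iron and reduces the sulfonyl radical to sulfinate. The closest known reaction type is the dealkenylative alkynylation of isopropenyl terpenoids (ozonolysis, catalytic iron salt, ascorbic acid, alkynyl sulfone), a relative of radical alkynylation with alkynyl sulfones. No ring is closed. The only new stereocentre is C4a: the planar radical should be captured anti to the neighbouring CH2OTBS group (trans product drawn), but this centre need not be controlled because it becomes trigonal in step 10, so both epimers converge. The step needs chemoselectivity for the isopropenyl alkene over the enone, secured by the electron-poor ring alkene, and integrity of C8a, secured because the radical is formed next to C8a and not at it, under non-basic conditions.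

Step 6
Reactants: 9 (5S,6S)-6-[(TBS-oxy)methyl]-2-methyl-5-[(trimethylsilyl)ethynyl]cyclohex-2-en-1-one
Product: 11 (1S,5S,6S)-6-[(TBS-oxy)methyl]-5-ethynyl-2-methylcyclohex-2-en-1-ol, via silylalkynyl allylic alcohol 10 (not isolated)
Conditions: NaBH4, CeCl3·7H2O, MeOH, −40 to 0 °C; then K2CO3 (cat.), 25 °C
Reagents that add atoms: none
Why: Luche 1,2-reduction; axial hydride delivery to the half-chair with both ring substituents pseudo-equatorial should give the pseudo-equatorial alcohol, trans to the CH2OTBS group (this sets C8, in the same sense as carvone gives cis-carveol), and carbonate in methanol then cleaves the C(sp)–Si bond once the beta-silyloxy ketone is gone.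

Step 7
Reactants: 11 (1S,5S,6S)-6-[(TBS-oxy)methyl]-5-ethynyl-2-methylcyclohex-2-en-1-ol; 3 2,4-bis(TBS-oxy)-6-methylbenzoyl chloride
Product: 12 (1S,5S,6S)-6-[(TBS-oxy)methyl]-5-ethynyl-2-methylcyclohex-2-en-1-yl 2,4-bis(TBS-oxy)-6-methylbenzoate
Conditions: NaN(SiMe3)2 (1.0 equiv), THF, −78 °C; then 3, −78 to 0 °C
Reagents that add atoms: none
Why: O-acylation of a sodium alkoxide by a hindered aroyl chloride (one equivalent of base takes the hydroxyl proton, not the alkyne proton); placing the ester here avoids a late acylation next to the tertiary alcohol, and the hindered benzoate resists migration and hydrolysis in later steps.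

Step 8
Reactants: 12 (1S,5S,6S)-6-[(TBS-oxy)methyl]-5-ethynyl-2-methylcyclohex-2-en-1-yl 2,4-bis(TBS-oxy)-6-methylbenzoate
Product: 13 (1S,2S,3S,5S,6S)-6-[(TBS-oxy)methyl]-5-ethynyl-2,3-dihydroxy-2-methylcyclohexyl 2,4-bis(TBS-oxy)-6-methylbenzoate
Conditions: OsO4 (cat.), N-methylmorpholine N-oxide, MeSO2NH2, acetone/H2O, 25 °C
Reagents that add atoms: N-methylmorpholine N-oxide, C[N+]1([O-])CCOCC1; water, O
Why: Catalytic osmium tetroxide dihydroxylation; the suprafacial addition should occur on the face opposite to the bulky allylic aroyloxy group (the usual sense for allylic esters and ethers), which places the tertiary C7–OH trans to O8 and so sets C7; the alkyne is inert to the reagent.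

Step 9
Reactants: 13 (1S,2S,3S,5S,6S)-6-[(TBS-oxy)methyl]-5-ethynyl-2,3-dihydroxy-2-methylcyclohexyl 2,4-bis(TBS-oxy)-6-methylbenzoate; 14 (E)-1-bromoprop-1-ene
Product: 15 (1S,2S,3S,5S,6S)-6-[(TBS-oxy)methyl]-2,3-dihydroxy-2-methyl-5-[(3E)-pent-3-en-1-yn-1-yl]cyclohexyl 2,4-bis(TBS-oxy)-6-methylbenzoate
Conditions: Pd(PPh3)4 (cat.), CuI (cat.), iPr2NH, THF, 25 °C
Reagents that add atoms: none
Why: Sonogashira coupling (oxidative addition to zerovalent palladium, transmetalation from the copper acetylide, reductive elimination) with retention of the E geometry; it follows step 8 because the propenyl alkene would otherwise compete for osmium.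

Step 10
Reactants: 15 (1S,2S,3S,5S,6S)-6-[(TBS-oxy)methyl]-2,3-dihydroxy-2-methyl-5-[(3E)-pent-3-en-1-yn-1-yl]cyclohexyl 2,4-bis(TBS-oxy)-6-methylbenzoate
Product: 17 (1S,2R,6S)-6-[(TBS-oxy)methyl]-2-hydroxy-2-methyl-3-oxo-5-[(3E)-pent-3-en-1-yn-1-yl]cyclohex-4-en-1-yl 2,4-bis(TBS-oxy)-6-methylbenzoate, via saturated ketol 16 (not isolated)
Conditions: IBX (excess), DMSO, 25 °C, then 70 °C
Reagents that add atoms: none
Why: IBX oxidises the secondary alcohol of the 1,2-diol without glycol cleavage and, on warming, dehydrogenates the ketone through its enol; C7 is quaternary, so the new double bond can only form between C5 and C4a, which erases the temporary stereocentre at C4a and puts the alkyne in conjugation.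

Step 11
Reactants: 17 (1S,2R,6S)-6-[(TBS-oxy)methyl]-2-hydroxy-2-methyl-3-oxo-5-[(3E)-pent-3-en-1-yn-1-yl]cyclohex-4-en-1-yl 2,4-bis(TBS-oxy)-6-methylbenzoate
Product: 18 (1S,2R,6S)-2-hydroxy-6-(hydroxymethyl)-2-methyl-3-oxo-5-[(3E)-pent-3-en-1-yn-1-yl]cyclohex-4-en-1-yl 2,4-dihydroxy-6-methylbenzoate
Conditions: Et3N·3HF, THF/MeCN, 25 °C
Reagents that add atoms: none
Why: Fluoride cleaves the two aryl silyl ethers and the primary silyl ether in one operation under nearly neutral conditions, which the acyloxy ketone (H8a is gamma to the enone and beta to the ester oxygen) and the tertiary ketol should tolerate.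

Step 12
Reactants: 18 (1S,2R,6S)-2-hydroxy-6-(hydroxymethyl)-2-methyl-3-oxo-5-[(3E)-pent-3-en-1-yn-1-yl]cyclohex-4-en-1-yl 2,4-dihydroxy-6-methylbenzoate
Product: 19 (7R,8S,8aS)-7-hydroxy-7-methyl-6-oxo-3-[(1E)-prop-1-en-1-yl]-1,7,8,8a-tetrahydro-6H-isochromen-8-yl 2,4-dihydroxy-6-methylbenzoate (target)
Conditions: (Ph3P)AuNTf2 (cat.), THF, 25 °C
Reagents that add atoms: none
Why: 6-endo-dig hydroalkoxylation (cycloisomerisation) under monovalent gold catalysis: the primary hydroxyl adds anti to the gold-bound alkyne at C3, the terminus that is delta to the ketone and carries the propenyl donor, and protodeauration at C4 gives the dienol ether. The 5-exo mode would put oxygen on C4 against the enone polarisation, and the ketone oxygen cannot reach the alkyne because C6 and C4 are trans on the C4a=C5 bond; no stereocentre is touched and no base is present.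

## Compound list

1 | orsellinic acid (2,4-dihydroxy-6-methylbenzoic acid) | Cc1cc(O)cc(O)c1C(=O)O | starting material
2 | tert-butyldimethylsilyl 2,4-bis[(tert-butyldimethylsilyl)oxy]-6-methylbenzoate | Cc1cc(O[Si](C)(C)C(C)(C)C)cc(O[Si](C)(C)C(C)(C)C)c1C(=O)O[Si](C)(C)C(C)(C)C | intermediate
3 | 2,4-bis[(tert-butyldimethylsilyl)oxy]-6-methylbenzoyl chloride | Cc1cc(O[Si](C)(C)C(C)(C)C)cc(O[Si](C)(C)C(C)(C)C)c1C(Cl)=O | intermediate
4 | (S)-(+)-carvone, (5S)-2-methyl-5-(prop-1-en-2-yl)cyclohex-2-en-1-one | CC(=C)[C@H]1CC=C(C)C(=O)C1 | starting material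
5 | (5S,6S)-6-(hydroxymethyl)-2-methyl-5-(prop-1-en-2-yl)cyclohex-2-en-1-one | CC(=C)[C@H]1CC=C(C)C(=O)[C@@H]1CO | intermediate
6 | (5S,6S)-6-{[(tert-butyldimethylsilyl)oxy]methyl}-2-methyl-5-(prop-1-en-2-yl)cyclohex-2-en-1-one | CC(=C)[C@H]1CC=C(C)C(=O)[C@@H]1CO[Si](C)(C)C(C)(C)C | intermediate
7 | 1-methyl-4-{[(trimethylsilyl)ethynyl]sulfonyl}benzene | Cc1ccc(cc1)S(=O)(=O)C#C[Si](C)(C)C | starting material
8 | (5S,6S)-6-{[(tert-butyldimethylsilyl)oxy]methyl}-5-(1-hydroperoxy-1-methoxyethyl)-2-methylcyclohex-2-en-1-one (both epimers at the peroxyketal carbon) | COC(C)(OO)[C@H]1CC=C(C)C(=O)[C@@H]1CO[Si](C)(C)C(C)(C)C | intermediate (not isolated)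
9 | (5S,6S)-6-{[(tert-butyldimethylsilyl)oxy]methyl}-2-methyl-5-[(trimethylsilyl)ethynyl]cyclohex-2-en-1-one | C[Si](C)(C)C#C[C@H]1CC=C(C)C(=O)[C@@H]1CO[Si](C)(C)C(C)(C)C | intermediate
10 | (1S,5S,6S)-6-{[(tert-butyldimethylsilyl)oxy]methyl}-2-methyl-5-[(trimethylsilyl)ethynyl]cyclohex-2-en-1-ol | C[Si](C)(C)C#C[C@H]1CC=C(C)[C@@H](O)[C@@H]1CO[Si](C)(C)C(C)(C)C | intermediate (not isolated)
11 | (1S,5S,6S)-6-{[(tert-butyldimethylsilyl)oxy]methyl}-5-ethynyl-2-methylcyclohex-2-en-1-ol | C#C[C@H]1CC=C(C)[C@@H](O)[C@@H]1CO[Si](C)(C)C(C)(C)C | intermediate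
12 | (1S,5S,6S)-6-{[(tert-butyldimethylsilyl)oxy]methyl}-5-ethynyl-2-methylcyclohex-2-en-1-yl 2,4-bis[(tert-butyldimethylsilyl)oxy]-6-methylbenzoate | C#C[C@H]1CC=C(C)[C@@H](OC(=O)c2c(C)cc(O[Si](C)(C)C(C)(C)C)cc2O[Si](C)(C)C(C)(C)C)[C@@H]1CO[Si](C)(C)C(C)(C)C | intermediate
13 | (1S,2S,3S,5S,6S)-6-{[(tert-butyldimethylsilyl)oxy]methyl}-5-ethynyl-2,3-dihydroxy-2-methylcyclohexyl 2,4-bis[(tert-butyldimethylsilyl)oxy]-6-methylbenzoate | C#C[C@H]1C[C@H](O)[C@](C)(O)[C@@H](OC(=O)c2c(C)cc(O[Si](C)(C)C(C)(C)C)cc2O[Si](C)(C)C(C)(C)C)[C@@H]1CO[Si](C)(C)C(C)(C)C | intermediate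
14 | (E)-1-bromoprop-1-ene | C/C=C/Br | starting material
15 | (1S,2S,3S,5S,6S)-6-{[(tert-butyldimethylsilyl)oxy]methyl}-2,3-dihydroxy-2-methyl-5-[(3E)-pent-3-en-1-yn-1-yl]cyclohexyl 2,4-bis[(tert-butyldimethylsilyl)oxy]-6-methylbenzoate | C/C=C/C#C[C@H]1C[C@H](O)[C@](C)(O)[C@@H](OC(=O)c2c(C)cc(O[Si](C)(C)C(C)(C)C)cc2O[Si](C)(C)C(C)(C)C)[C@@H]1CO[Si](C)(C)C(C)(C)C | intermediate
16 | (1S,2R,5S,6S)-6-{[(tert-butyldimethylsilyl)oxy]methyl}-2-hydroxy-2-methyl-3-oxo-5-[(3E)-pent-3-en-1-yn-1-yl]cyclohexyl 2,4-bis[(tert-butyldimethylsilyl)oxy]-6-methylbenzoate | C/C=C/C#C[C@H]1CC(=O)[C@](C)(O)[C@@H](OC(=O)c2c(C)cc(O[Si](C)(C)C(C)(C)C)cc2O[Si](C)(C)C(C)(C)C)[C@@H]1CO[Si](C)(C)C(C)(C)C | intermediate (not isolated)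
17 | (1S,2R,6S)-6-{[(tert-butyldimethylsilyl)oxy]methyl}-2-hydroxy-2-methyl-3-oxo-5-[(3E)-pent-3-en-1-yn-1-yl]cyclohex-4-en-1-yl 2,4-bis[(tert-butyldimethylsilyl)oxy]-6-methylbenzoate | C/C=C/C#CC1=CC(=O)[C@](C)(O)[C@@H](OC(=O)c2c(C)cc(O[Si](C)(C)C(C)(C)C)cc2O[Si](C)(C)C(C)(C)C)[C@@H]1CO[Si](C)(C)C(C)(C)C | intermediate
18 | (1S,2R,6S)-2-hydroxy-6-(hydroxymethyl)-2-methyl-3-oxo-5-[(3E)-pent-3-en-1-yn-1-yl]cyclohex-4-en-1-yl 2,4-dihydroxy-6-methylbenzoate | C/C=C/C#CC1=CC(=O)[C@](C)(O)[C@@H](OC(=O)c2c(C)cc(O)cc2O)[C@@H]1CO | intermediate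
19 | (7R,8S,8aS)-7-hydroxy-7-methyl-6-oxo-3-[(1E)-prop-1-en-1-yl]-1,7,8,8a-tetrahydro-6H-isochromen-8-yl 2,4-dihydroxy-6-methylbenzoate | C/C=C/C1=CC2=CC(=O)[C@](C)(O)[C@@H](OC(=O)c3c(C)cc(O)cc3O)[C@@H]2CO1 | target

## Step count and least certain steps

Total: 12 steps. Longest linear sequence: 10 steps (4 to 19, steps 3 to 12); the aroyl chloride 3 takes 2 steps from 1.

Step 5 (key step). What may go wrong: over-ozonolysis of the ring alkene, reduction of the C4a radical to C–H by hydrogen-atom transfer before it meets 7, or radical addition to the silyl-bearing alkyne carbon. Fallback (sets out from 6, comes back at 11): the same bond is cut by polar chemistry. Ozonolysis of 6 with Me2S work-up should give the methyl ketone F1. Kinetic enolisation of the acetyl group with LiN(iPr)2 and trapping with ClP(O)(OEt)2 gives the enol phosphate F2. NaBH4/CeCl3·7H2O reduces the enone to the enol phosphate alcohol F3. Excess LiN(iPr)2 then eliminates diethyl phosphate to the terminal alkyne, which is 11.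

Step 3. What may go wrong: retro-aldol cleavage or dehydration of the beta-hydroxy ketone during work-up, double hydroxymethylation, or erratic delivery of gaseous formaldehyde. Fallback (sets out from 4, comes back at 5): 4 is converted with LiN(iPr)2 and Me3SiCl into the silyl dienol ether F4, which is hydroxymethylated by a Mukaiyama aldol reaction with aqueous formaldehyde and Yb(OTf)3 to give 5.

Step 7. What may go wrong: slow acylation caused by the two ortho substituents of 3, or silyl transfer from an aryl silyl ether to the alkoxide. Fallback (sets out from 1 and 11, comes back at 12): the acyl donor is changed to a tied-back salicylate. 1 is condensed with acetone (trifluoroacetic anhydride, trifluoroacetic acid) to the benzodioxinone F5 and silylated to the silyl ether F6. The sodium alkoxide of 11 opens F6 at its carbonyl group with loss of acetone to the salicylate ester F7. TBSCl/imidazole on the freed ortho phenol gives 12.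

Step 8. What may go wrong: poor facial selectivity if the pseudo-equatorial aroyloxy group shields too little, or slow hydrolysis of the hindered osmate ester. Fallback (sets out from 12, comes back at 13, no new compound): control is moved from the substrate to the reagent, with stoichiometric OsO4 bound to (DHQ)2PHAL in CH2Cl2 at −78 °C and reductive work-up; the ligand mnemonic places this ligand on the face opposite to the ester.

Step 10. What may go wrong: stalling at ketol 16, or oxidation at the benzylic methyl group or at the allylic positions of the enyne at the temperature needed for dehydrogenation. Fallback (sets out from 15, comes back at 17): Dess–Martin periodinane gives 16, which is isolated. Me3SiOTf/Et3N converts it into the bis(trimethylsilyl) enol ether F8. Saegusa–Ito oxidation with Pd(OAc)2 in MeCN gives the enone silyl ether F9. Citric acid in MeOH removes the tertiary silyl ether to give 17.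

## Further compounds

F1 | step 5 | (5S,6S)-5-acetyl-6-{[(tert-butyldimethylsilyl)oxy]methyl}-2-methylcyclohex-2-en-1-one | CC(=O)[C@H]1CC=C(C)C(=O)[C@@H]1CO[Si](C)(C)C(C)(C)C
F2 | step 5 | diethyl 1-[(1S,6S)-6-{[(tert-butyldimethylsilyl)oxy]methyl}-4-methyl-5-oxocyclohex-3-en-1-yl]ethenyl phosphate | C=C(OP(=O)(OCC)OCC)[C@H]1CC=C(C)C(=O)[C@@H]1CO[Si](C)(C)C(C)(C)C
F3 | step 5 | diethyl 1-[(1S,5S,6S)-6-{[(tert-butyldimethylsilyl)oxy]methyl}-5-hydroxy-4-methylcyclohex-3-en-1-yl]ethenyl phosphate | C=C(OP(=O)(OCC)OCC)[C@H]1CC=C(C)[C@@H](O)[C@@H]1CO[Si](C)(C)C(C)(C)C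
F4 | step 3 | trimethyl{[(3S)-6-methyl-3-(prop-1-en-2-yl)cyclohexa-1,5-dien-1-yl]oxy}silane | CC(=C)[C@H]1CC=C(C)C(O[Si](C)(C)C)=C1
F5 | step 7 | 7-hydroxy-2,2,5-trimethyl-4H-1,3-benzodioxin-4-one | Cc1cc(O)cc2OC(C)(C)OC(=O)c12
F6 | step 7 | 7-[(tert-butyldimethylsilyl)oxy]-2,2,5-trimethyl-4H-1,3-benzodioxin-4-one | Cc1cc(O[Si](C)(C)C(C)(C)C)cc2OC(C)(C)OC(=O)c12
F7 | step 7 | (1S,5S,6S)-6-{[(tert-butyldimethylsilyl)oxy]methyl}-5-ethynyl-2-methylcyclohex-2-en-1-yl 4-[(tert-butyldimethylsilyl)oxy]-2-hydroxy-6-methylbenzoate | C#C[C@H]1CC=C(C)[C@@H](OC(=O)c2c(C)cc(O[Si](C)(C)C(C)(C)C)cc2O)[C@@H]1CO[Si](C)(C)C(C)(C)C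
F0 | step 8 | none | none
F8 | step 10 | (1S,2R,5R,6S)-6-{[(tert-butyldimethylsilyl)oxy]methyl}-2-methyl-5-[(3E)-pent-3-en-1-yn-1-yl]-2,3-bis[(trimethylsilyl)oxy]cyclohex-3-en-1-yl 2,4-bis[(tert-butyldimethylsilyl)oxy]-6-methylbenzoate | C/C=C/C#C[C@H]1C=C(O[Si](C)(C)C)[C@](C)(O[Si](C)(C)C)[C@@H](OC(=O)c2c(C)cc(O[Si](C)(C)C(C)(C)C)cc2O[Si](C)(C)C(C)(C)C)[C@@H]1CO[Si](C)(C)C(C)(C)C
F9 | step 10 | (1S,2R,6S)-6-{[(tert-butyldimethylsilyl)oxy]methyl}-2-methyl-3-oxo-5-[(3E)-pent-3-en-1-yn-1-yl]-2-[(trimethylsilyl)oxy]cyclohex-4-en-1-yl 2,4-bis[(tert-butyldimethylsilyl)oxy]-6-methylbenzoate | C/C=C/C#CC1=CC(=O)[C@](C)(O[Si](C)(C)C)[C@@H](OC(=O)c2c(C)cc(O[Si](C)(C)C(C)(C)C)cc2O[Si](C)(C)C(C)(C)C)[C@@H]1CO[Si](C)(C)C(C)(C)C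
A1 | alternative 1 | 2,4-dihydroxy-3-methyl-6-[(3E)-pent-3-en-1-yn-1-yl]benzaldehyde | C/C=C/C#Cc1cc(O)c(C)c(O)c1C=O
A2 | alternative 1 | (7S)-7-hydroxy-7-methyl-3-[(1E)-prop-1-en-1-yl]-6H-isochromene-6,8(7H)-dione (same spatial arrangement at C7 as the target) | C/C=C/C1=CC2=CC(=O)[C@](C)(O)C(=O)C2=CO1
A3 | alternative 2 | 4-{[(tert-butyldimethylsilyl)oxy]methyl}-6-oxo-3-[(3E)-pent-3-en-1-yn-1-yl]-5-[(triethylsilyl)oxy]heptanal, configured at C8 and C8a as in the target, either epimer at C4a | O=CCC(C#C/C=C/C)[C@@H](CO[Si](C)(C)C(C)(C)C)[C@H](O[Si](CC)(CC)CC)C(C)=O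
A4 | alternative 2 | 4-{[(tert-butyldimethylsilyl)oxy]methyl}-2-hydroxy-2-methyl-5-[(3E)-pent-3-en-1-yn-1-yl]-3-[(triethylsilyl)oxy]cyclohexan-1-one, configured at C7, C8 and C8a as in the target, either epimer at C4a | C/C=C/C#CC1CC(=O)[C@](C)(O)[C@@H](O[Si](CC)(CC)CC)[C@@H]1CO[Si](C)(C)C(C)(C)C
A5 | alternative 3 | (1E)-1-methoxy-2-methyl-3-[(trimethylsilyl)oxy]buta-1,3-diene | CO/C=C(\C)C(=C)O[Si](C)(C)C
A6 | alternative 3 | ethyl (2E,6E)-octa-2,6-dien-4-ynoate | CCOC(=O)/C=C/C#C/C=C/C
A7 | alternative 3 | ethyl 2-methoxy-3-methyl-6-[(3E)-pent-3-en-1-yn-1-yl]-4-[(trimethylsilyl)oxy]cyclohex-3-ene-1-carboxylate, endo adduct, racemic, one enantiomer drawn | C/C=C/C#C[C@@H]1CC(O[Si](C)(C)C)=C(C)[C@@H](OC)[C@H]1C(=O)OCC
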